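**Retrosynthetic overview**
- The strategy rests on ring C of the flavanone: O1–C8a–C4a–C4 on ring A is a heterodiene (an o-quinone methide at the aldehyde oxidation level) and C2–C3, carrying ring B, is a styrene. Cutting C3–C4 and O1–C2 gives salicylaldehyde 7 and styrene 12.
- C4 passes through the cycloaddition as a methyl ether (from trimethyl orthoformate) and is oxidised to the ketone afterwards; the chelated 5-OH is freed last from its methyl ether.
- 7 comes from 3,5-dimethoxyphenol: TIPS ether, metalation between the two methoxy groups and prenylation, desilylation, ortho-formylation. 12 comes from 2-bromo-3,4-dimethoxybenzaldehyde: methylenation, then Br–Li exchange and geranylation.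
- Ring order: rings A and B are purchased benzene rings; the pyran ring C is the only ring formed (step 7), together with the C2 stereocentre.

Key step: step 7

Abbreviations: prenyl = 3-methylbut-2-en-1-yl; geranyl = (2E)-3,7-dimethylocta-2,6-dien-1-yl.

Assumption: the sense of induction of the chiral acid in step 7 cannot be predicted with confidence. The catalyst enantiomer that delivers the (2S) series would be selected in a pilot run, and the CD spectrum of flavanone 16 should confirm the C2 configuration.

Remark: 8 is a catalogue compound; the position of its bromine fixes the site of geranylation.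

**Step 1**
Reactants: 1 3,5-dimethoxyphenol
Product: 2 (3,5-dimethoxyphenoxy)triisopropylsilane
Conditions: TIPSCl, imidazole, DMF, rt
Reagents that add atoms: triisopropylsilyl chloride, CC(C)[Si](Cl)(C(C)C)C(C)C
Why: Standard O-silylation of a phenol; the bulky TIPS ether withstands n-BuLi and makes this oxygen a poor directing group, so the next metalation is left to the two methoxy groups.

**Step 2**
Reactants: 2 (3,5-dimethoxyphenoxy)triisopropylsilane; 3 prenyl bromide
Product: 5 (3,5-dimethoxy-4-prenylphenoxy)triisopropylsilane, via aryllithium 4 (not isolated)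
Conditions: n-BuLi, TMEDA, THF, 0 °C; CuI (10 mol%), then 3, −78 → 0 °C
Reagents that add atoms: none
Why: Directed ortho-metalation should occur at the C–H flanked by both methoxy groups (the shielded silyl ether does not direct), and copper-catalysed SN2 allylation of the aryllithium at the primary carbon of prenyl bromide places the prenyl group para to the oxygen that becomes O1.

**Step 3**
Reactants: 5 (3,5-dimethoxy-4-prenylphenoxy)triisopropylsilane
Product: 6 3,5-dimethoxy-4-prenylphenol
Conditions: TBAF, THF, 0 °C; aqueous work-up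
Reagents that add atoms: none
Why: Fluoride cleavage of an aryl silyl ether is fast at 0 °C and leaves the alkene and methyl ethers untouched.

**Step 4**
Reactants: 6 3,5-dimethoxy-4-prenylphenol
Product: 7 6-hydroxy-2,4-dimethoxy-3-prenylbenzaldehyde
Conditions: MgCl2, Et3N, (CH2O)n, MeCN, reflux; cold dilute HCl work-up
Reagents that add atoms: formaldehyde (as paraformaldehyde), C=O
Why: Magnesium phenoxide-directed ortho-formylation (Casnati–Skattebøl) delivers the formyl group only ortho to the OH, the two ortho sites being equivalent and the para site blocked, under conditions too mild to touch the prenyl alkene, which has no free OH beside it.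

**Step 5**
Reactants: 8 2-bromo-3,4-dimethoxybenzaldehyde
Product: 9 2-bromo-1-ethenyl-3,4-dimethoxybenzene
Conditions: Ph3PCH3Br, KOtBu, THF, 0 °C → rt
Reagents that add atoms: methyltriphenylphosphonium bromide, C[P+](c1ccccc1)(c1ccccc1)c1ccccc1.[Br-]
Why: Wittig methylenation of a non-enolisable aryl aldehyde; the aryl bromide is inert to the ylide.

**Step 6**
Reactants: 9 2-bromo-1-ethenyl-3,4-dimethoxybenzene; 10 geranyl bromide
Product: 12 1-ethenyl-2-geranyl-3,4-dimethoxybenzene, via aryllithium 11 (not isolated)
Conditions: n-BuLi, THF, −78 °C; CuBr·SMe2 (10 mol%), then 10, −78 → −20 °C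
Reagents that add atoms: none
Why: Bromine–lithium exchange at −78 °C is faster than addition of the organolithium to the vinyl group, and copper-catalysed SN2 allylation at C1 of geranyl bromide should keep the E geometry of the chain.

**Step 7**
Reactants: 7 6-hydroxy-2,4-dimethoxy-3-prenylbenzaldehyde; 12 1-ethenyl-2-geranyl-3,4-dimethoxybenzene
Product: 15 (2S,4S)-2-(2-geranyl-3,4-dimethoxyphenyl)-4,5,7-trimethoxy-6-prenylchromane, via dimethyl acetal 13 (not isolated), via methoxy o-quinone methide 14 (not isolated)
Conditions: HC(OMe)3 (1.5 equiv), 3,3′-bis(2,4,6-triisopropylphenyl)-H8-BINOL N-triflylphosphoramide (5 mol%) of the handedness that delivers the (2S) product, 5 Å MS, toluene, −40 °C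
Reagents that add atoms: trimethyl orthoformate, COC(OC)OC
Why: Proposed new method: acid-catalysed acetalisation of 7 gives 13, which loses methanol under the chiral acid to give 14, present as its O-protonated form, a 2-hydroxyaryl oxocarbenium ion paired and hydrogen-bonded with the chiral phosphoramide anion; the CH2 terminus of styrene 12 adds to the carbenium carbon (future C4) and the benzylic cation, stabilised by the para 4′-methoxy group, is captured by the phenol oxygen, so that C3–C4 and O1–C2 form in one formal inverse-demand oxa-[4+2] event. The closest known reactions are the Lewis-acid three-component coupling of salicylaldehydes, trimethyl orthoformate and styrenes to racemic 4-methoxy-2-arylchromans and the chiral N-triflylphosphoramide-catalysed cycloaddition of aryl-substituted o-quinone methides with styrenes; new here is a chiral anion controlling an alkoxy-substituted o-quinone methide. The pyran ring closes either in a concerted asynchronous cycloaddition or, stepwise, by 6-exo-trig attack of the phenol oxygen on the p-quinoid benzylic cation. C2 is set by the catalyst, whose anion bridges the phenol O–H and the cationic carbon and shields one face in the C–O bond-forming step; C4 follows from an endo-type (cis) arrangement and is of no consequence, since either C4 epimer converges in step 8. The step needs regioselectivity, secured by the polarity match of carbenium carbon and styrene terminus; chemoselectivity for the styrene over the three trisubstituted alkenes, secured by its higher π-nucleophilicity and by the absence of a free OH beside the prenyl group; and configurational stability at C2, secured by low temperature, catalytic acid and sieves that take up methanol.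

**Step 8**
Reactants: 15 (2S,4S)-2-(2-geranyl-3,4-dimethoxyphenyl)-4,5,7-trimethoxy-6-prenylchromane
Product: 16 (2S)-2-(2-geranyl-3,4-dimethoxyphenyl)-5,7-dimethoxy-6-prenylchroman-4-one
Conditions: DDQ (1.3 equiv), CH2Cl2/pH 7 buffer (10:1), 0 °C
Reagents that add atoms: water, O
Why: DDQ oxidation of an electron-rich benzylic ether: hydride is abstracted from C4–H, which is activated by the trioxygenated ring A and the methoxy oxygen, and water adds to the oxocarbenium ion with loss of methanol to give the aryl ketone, while C2–H (on the less electron-rich ring B) and the benzylic–allylic CH2 groups (held out of alignment by two ortho substituents) should react more slowly and the buffer protects the acid-labile C2–O bond.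

**Step 9**
Reactants: 16 (2S)-2-(2-geranyl-3,4-dimethoxyphenyl)-5,7-dimethoxy-6-prenylchroman-4-one
Product: 17 (2S)-2-(2-geranyl-3,4-dimethoxyphenyl)-5-hydroxy-7-methoxy-6-prenylchroman-4-one
Conditions: MgI2·OEt2, THF, 50 °C; aqueous work-up
Reagents that add atoms: none
Why: Chelation-controlled demethylation: Mg(II) bound between the C4 carbonyl and the peri C5 methoxy oxygen lets iodide remove only that methyl group by SN2, and the aprotic, non-basic medium should neither add the freed C5–OH across the C6 prenyl alkene nor open the ring at C2, so the (2S) centre set in step 7 is kept.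

**Compound list**
1 | 3,5-dimethoxyphenol | COc1cc(O)cc(OC)c1 | starting material
2 | (3,5-dimethoxyphenoxy)triisopropylsilane | COc1cc(OC)cc(O[Si](C(C)C)(C(C)C)C(C)C)c1 | intermediate
3 | prenyl bromide | CC(C)=CCBr | starting material
4 | 2,6-dimethoxy-4-(triisopropylsilyloxy)phenyllithium (not isolated) | COc1cc(O[Si](C(C)C)(C(C)C)C(C)C)cc(OC)c1[Li] | intermediate
5 | (3,5-dimethoxy-4-prenylphenoxy)triisopropylsilane | COc1cc(O[Si](C(C)C)(C(C)C)C(C)C)cc(OC)c1CC=C(C)C | intermediate
6 | 3,5-dimethoxy-4-prenylphenol | COc1cc(O)cc(OC)c1CC=C(C)C | intermediate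
7 | 6-hydroxy-2,4-dimethoxy-3-prenylbenzaldehyde | COc1cc(O)c(C=O)c(OC)c1CC=C(C)C | intermediate
8 | 2-bromo-3,4-dimethoxybenzaldehyde | COc1ccc(C=O)c(Br)c1OC | starting material
9 | 2-bromo-1-ethenyl-3,4-dimethoxybenzene | C=Cc1ccc(OC)c(OC)c1Br | intermediate
10 | geranyl bromide | BrC/C=C(\C)CCC=C(C)C | starting material
11 | 6-ethenyl-2,3-dimethoxyphenyllithium (not isolated) | C=Cc1ccc(OC)c(OC)c1[Li] | intermediate
12 | 1-ethenyl-2-geranyl-3,4-dimethoxybenzene | C=Cc1ccc(OC)c(OC)c1C/C=C(\C)CCC=C(C)C | intermediate
13 | 2-(dimethoxymethyl)-3,5-dimethoxy-4-prenylphenol (not isolated) | COc1cc(O)c(C(OC)OC)c(OC)c1CC=C(C)C | intermediate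
14 | 3,5-dimethoxy-6-(methoxymethylidene)-4-prenylcyclohexa-2,4-dien-1-one (not isolated) | COC=C1C(=O)C=C(OC)C(CC=C(C)C)=C1OC | intermediate
15 | (2S,4S)-2-(2-geranyl-3,4-dimethoxyphenyl)-4,5,7-trimethoxy-6-prenylchromane (2,4-cis) | COc1cc2c(c(OC)c1CC=C(C)C)[C@@H](OC)C[C@@H](c1ccc(OC)c(OC)c1C/C=C(\C)CCC=C(C)C)O2 | intermediate
16 | (2S)-2-(2-geranyl-3,4-dimethoxyphenyl)-5,7-dimethoxy-6-prenylchroman-4-one | COc1cc2c(c(OC)c1CC=C(C)C)C(=O)C[C@@H](c1ccc(OC)c(OC)c1C/C=C(\C)CCC=C(C)C)O2 | intermediate
17 | (2S)-2-(2-geranyl-3,4-dimethoxyphenyl)-5-hydroxy-7-methoxy-6-prenylchroman-4-one (CNP0112088.1) | COc1cc2c(c(O)c1CC=C(C)C)C(=O)C[C@@H](c1ccc(OC)c(OC)c1C/C=C(\C)CCC=C(C)C)O2 | target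

**Step count**
Total: 9 steps. Longest linear sequence: 7 steps (steps 1, 2, 3, 4, 7, 8, 9).

**Steps most likely to fail**

Step 7 (proposed new method). The chiral anion may fail to discriminate the two faces in the ring-closing C–O step. The acid may also re-ionise the C2–O bond of the 4′-methoxybenzylic ether and erode the enantiomeric purity, or the electron-rich styrene may oligomerise cationically. The fallback uses known chemistry and moves stereocontrol from the cycloaddition to a resolution; it sets out from 7 and 12 and comes back at 16. The Sc(OTf)3-catalysed three-component coupling of 7, trimethyl orthoformate and 12 (CH2Cl2, rt), running through 13 and 14, should give racemic 2,4-cis-2-(2-geranyl-3,4-dimethoxyphenyl)-4,5,7-trimethoxy-6-prenylchromane F1. DDQ oxidation of F1 as in step 8 should then give racemic 2-(2-geranyl-3,4-dimethoxyphenyl)-5,7-dimethoxy-6-prenylchroman-4-one F2. Kinetic resolution of F2 by Ru(II)–TsDPEN transfer hydrogenation (HCO2H/Et3N), with the catalyst antipode that consumes the (2R)-ketone, should reduce that enantiomer to (2R,4R)-2-(2-geranyl-3,4-dimethoxyphenyl)-5,7-dimethoxy-6-prenylchroman-4-ol F3 and leave (2S)-flavanone 16, which is separated from F3 and carried into step 9.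

Step 8. DDQ may abstract hydride at the wrong C–H (C2–H of the 4′-methoxybenzylic ether, or a benzylic–allylic CH2), or over-oxidise through a 4-methoxyflav-3-ene to the flavone with loss of C2. The fallback sets out from 15 and comes back at 16, and replaces the hydride abstraction by solvolysis and alcohol oxidation. Mild aqueous acid (PPTS, THF/H2O, rt) should exchange the C4 methoxy group of 15 for hydroxyl through the doubly stabilised benzylic cation, giving (2S)-2-(2-geranyl-3,4-dimethoxyphenyl)-5,7-dimethoxy-6-prenylchroman-4-ol F4 as a mixture of C4 epimers. Dess–Martin periodinane (NaHCO3, CH2Cl2, 0 °C) should then oxidise F4 to 16.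

Step 9. Cleavage may be too slow at temperatures that hold C2; when forced by heat or stronger Lewis acids, the freed C5 hydroxyl may add across the C6 prenyl alkene or the ring may open at C2 and epimerise. The fallback carries the side chain as an allyl group, which gives no tertiary cation, and builds the prenyl alkene last; it sets out from 2, lithiated to aryllithium 4 as in step 2, and comes back at 17. Aryllithium 4 is alkylated with allyl bromide in place of 3 to give (4-allyl-3,5-dimethoxyphenoxy)triisopropylsilane F5. TBAF should convert F5 into 4-allyl-3,5-dimethoxyphenol F6, and magnesium-mediated formylation of F6 should give 3-allyl-6-hydroxy-2,4-dimethoxybenzaldehyde F7. Under the conditions of step 7, F7 and 12 should react through 4-allyl-2-(dimethoxymethyl)-3,5-dimethoxyphenol F8 and 4-allyl-3,5-dimethoxy-6-(methoxymethylidene)cyclohexa-2,4-dien-1-one F9 to give (2S,4S)-6-allyl-2-(2-geranyl-3,4-dimethoxyphenyl)-4,5,7-trimethoxychromane F10. DDQ as in step 8 should convert F10 into (2S)-6-allyl-2-(2-geranyl-3,4-dimethoxyphenyl)-5,7-dimethoxychroman-4-one F11. BCl3 (CH2Cl2, −78 °C) should cleave the chelated C5 methyl ether of F11 fast and cold to give (2S)-6-allyl-2-(2-geranyl-3,4-dimethoxyphenyl)-5-hydroxy-7-methoxychroman-4-one F12. Cross-metathesis of F12 with 2-methyl-2-butene (second-generation Grubbs catalyst, CH2Cl2, 35 °C) should convert the terminal alkene into the prenyl group and give 17; the trisubstituted alkenes of the geranyl chain are much slower metathesis partners.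

**Further compounds**
F1 | step 7 | racemic 2,4-cis-2-(2-geranyl-3,4-dimethoxyphenyl)-4,5,7-trimethoxy-6-prenylchromane | COc1cc2c(c(OC)c1CC=C(C)C)C(OC)CC(c1ccc(OC)c(OC)c1C/C=C(\C)CCC=C(C)C)O2
F2 | step 7 | racemic 2-(2-geranyl-3,4-dimethoxyphenyl)-5,7-dimethoxy-6-prenylchroman-4-one | COc1cc2c(c(OC)c1CC=C(C)C)C(=O)CC(c1ccc(OC)c(OC)c1C/C=C(\C)CCC=C(C)C)O2
F3 | step 7 | (2R,4R)-2-(2-geranyl-3,4-dimethoxyphenyl)-5,7-dimethoxy-6-prenylchroman-4-ol | COc1cc2c(c(OC)c1CC=C(C)C)[C@H](O)C[C@H](c1ccc(OC)c(OC)c1C/C=C(\C)CCC=C(C)C)O2
F4 | step 8 | (2S)-2-(2-geranyl-3,4-dimethoxyphenyl)-5,7-dimethoxy-6-prenylchroman-4-ol (C4 epimers) | COc1cc2c(c(OC)c1CC=C(C)C)C(O)C[C@@H](c1ccc(OC)c(OC)c1C/C=C(\C)CCC=C(C)C)O2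
F5 | step 9 | (4-allyl-3,5-dimethoxyphenoxy)triisopropylsilane | C=CCc1c(OC)cc(O[Si](C(C)C)(C(C)C)C(C)C)cc1OC
F6 | step 9 | 4-allyl-3,5-dimethoxyphenol | C=CCc1c(OC)cc(O)cc1OC
F7 | step 9 | 3-allyl-6-hydroxy-2,4-dimethoxybenzaldehyde | COc1cc(O)c(C=O)c(OC)c1CC=C
F8 | step 9 | 4-allyl-2-(dimethoxymethyl)-3,5-dimethoxyphenol | COc1cc(O)c(C(OC)OC)c(OC)c1CC=C
F9 | step 9 | 4-allyl-3,5-dimethoxy-6-(methoxymethylidene)cyclohexa-2,4-dien-1-one | COC=C1C(=O)C=C(OC)C(CC=C)=C1OC
F10 | step 9 | (2S,4S)-6-allyl-2-(2-geranyl-3,4-dimethoxyphenyl)-4,5,7-trimethoxychromane | COc1cc2c(c(OC)c1CC=C)[C@@H](OC)C[C@@H](c1ccc(OC)c(OC)c1C/C=C(\C)CCC=C(C)C)O2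
F11 | step 9 | (2S)-6-allyl-2-(2-geranyl-3,4-dimethoxyphenyl)-5,7-dimethoxychroman-4-one | COc1cc2c(c(OC)c1CC=C)C(=O)C[C@@H](c1ccc(OC)c(OC)c1C/C=C(\C)CCC=C(C)C)O2
F12 | step 9 | (2S)-6-allyl-2-(2-geranyl-3,4-dimethoxyphenyl)-5-hydroxy-7-methoxychroman-4-one | COc1cc2c(c(O)c1CC=C)C(=O)C[C@@H](c1ccc(OC)c(OC)c1C/C=C(\C)CCC=C(C)C)O2
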